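**The pitfall.** A ratio of two peaks can mislead when it is taken from one sample: at 6.00 min in the ash run, which is the flask asked about, isomer of the product A read 1.0%, with a scatter of 0.3 percentage points on it. So I pooled the readings, working in fractions of the charge.

| flask | starting material | catalyst | remark | time |
|---|---|---|---|---|
| ash | 35 mM | 4.6 mM | the very flask that is asked about, followed so far |  |
| maple | 23 mM | 4.6 mM | run made earlier |  |
| flask | 35 mM | 4.6 mM |  | 2.5 h |

| run | time / min | isomer of the product A / % | target / % |
|---|---|---|---|
| ash | 6.00 | 1.0 | 12.0 |
| ash | 10.0 | 1.4 | 19.2 |
| ash | 15.0 | 2.5 | 27.0 |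
| ash | 25.0 | 3.7 | 39.1 |
| ash | 50.0 | 5.3 | 58.4 |
| ash | 80.0 | 6.6 | 69.5 |
| maple | 20.0 | 2.8 | 32.8 |
| maple | 40.0 | 4.8 | 51.8 |
| maple | 50.0 | 5.2 | 57.8 |
| maple | 80.0 | 6.7 | 70.1 |
| maple | 120 | 7.6 | 76.2 |

(readings scatter by 0.3 percentage points)

1. ratio of isomer of the product A to target at 80 s
2. ratio of isomer of the product A to target at 12 min
3. ratio of isomer of the product A to target at 2.5 h



**Early ratio.** My first way took the ash samples up to 15.0 min: summed isomer of the product A over summed target gave 0.0842, the early selectivity factor s, meaning the ratio of the two products before the run has aged. My second way took the first maple sample, from a different charge of starting material, and gave 0.0854, about the same as s. I trusted that agreement and committed to about 0.0842 at 80 s and 12 min.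

**Late ratio.** For 2.5 h the two ways parted. Carrying s forward flat gave 0.0842, but the last maple sample, at 120 min, read 0.0997, which is higher. The pooled reading at 80.0 min lay between them, at 0.0953. The last maple increment, noisy as it was, read 0.148. So I judged the flat carry to be the one that cheated, and I committed to about 0.0997.

**The forecast.** It gave 0.083, 0.087 and 0.103, the last a little above mine, and it read the drift as “mainly parallel formation”.

**The flask.** The ash flask gave 0.0858 at 80 s, 0.0904 at 12 min and 0.0959 at 2.5 h, each inside the forecast's range, and the last is 1.14 times the reading s.

    starting material ⇌ other conformer, settled at all times (K = 0.0630)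
    starting material + catalyst → catalyst + target (k = 0.0890 /M/s)
    catalyst + other conformer → catalyst + isomer of the product A (k = 0.120 /M/s)
    target + catalyst ⇌ isomer of the product B + catalyst, rate k4*[catalyst]*[target] forward; the back reaction follows from the equilibrium constant (K = 0.130, k = 0.0560 /M/s)
    starting material → uncatalysed product (k = 1.10 × 10⁻⁵ /s)

In this flask the half-life of target by its forward conversion into isomer of the product B alone, 0.75 h with the other concentrations as charged, is shorter than the 2.5 h of the run. The backward turnover of that step came to 93% of the forward one, and at 2.5 h the flask held 10.1% isomer of the product B beside 78.0% target. In the neighbour with 2.8 mM of catalyst the ratio at 80 s was 0.0855, about s, and at 2.5 h it was 0.0957, with 8.69% of the charged starting material left.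

The earlier runs and the new flask were computed for substances that don't exist, and the scatter is random.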